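**Plan**
- Retrosynthesis: the four acetal groups go last. The two C–O bonds of the dioxane ring, O4–C3 and O1–C2, are then cut. The ring O1–C2–C3–O4–C4a–C8a joins both catechol oxygens of one piceatannol unit (ring A) to the two olefinic carbons of a second, so this cut gives two identical stilbenes.
- The monomer, piceatannol with its resorcinol hydroxyls masked, is cut at its C=C bond into a benzylphosphonate (from methyl 3,5-dihydroxybenzoate) and a silylated 3,4-dihydroxybenzaldehyde.
- Forward: the phosphonate arm (four steps) and the aldehyde (one step) are joined by Horner–Wadsworth–Emmons olefination, the catechol is unmasked, and Ag2O dimerisation closes the only new ring, the 1,4-dioxane.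
- Stereochemistry: the E olefin comes from the olefination and the trans C2/C3 relationship from reversible closure of a quinone methide. The (2R,3R) configuration comes from separating the racemate on a chiral stationary phase before the final deprotection, which cannot invert C3.

Key step: step 8

Assumption: the dioxane ring is numbered O1–C2–C3–O4 with C2 bearing the catechol ring, C3 the resorcinol ring and O4 para to the styryl arm (which then sits on C7); in this numbering the target is (2R,3R) and trans, and because the oxidant is achiral the key step is taken to give the trans racemate.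

**Route**

Step 1
Reactants: 1 methyl 3,5-dihydroxybenzoate
Product: 2 methyl 3,5-bis(methoxymethoxy)benzoate
Conditions: MOMCl, (i-Pr)2NEt, CH2Cl2, 0 °C to rt
Reagents that add atoms: chloromethyl methyl ether, COCCl
Why: Williamson-type O-alkylation of both phenols with the reactive chloromethyl ether under amine base leaves the ester untouched and gives acetals that should survive hydride, bromination, hot phosphite, strong base, fluoride and Ag2O.

Step 2
Reactants: 2 methyl 3,5-bis(methoxymethoxy)benzoate
Product: 3 [3,5-bis(methoxymethoxy)phenyl]methanol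
Conditions: LiAlH4, THF, 0 °C; aq. potassium sodium tartrate work-up
Reagents that add atoms: none
Why: Hydride reduction of a benzoate ester with LiAlH4 stops at the benzylic alcohol and does not touch aryl methoxymethyl ethers.

Step 3
Reactants: 3 [3,5-bis(methoxymethoxy)phenyl]methanol
Product: 4 1-(bromomethyl)-3,5-bis(methoxymethoxy)benzene
Conditions: CBr4, PPh3, CH2Cl2, 0 °C
Reagents that add atoms: carbon tetrabromide, BrC(Br)(Br)Br
Why: The Appel reaction converts the primary benzylic alcohol into the bromide through an alkoxyphosphonium salt under essentially neutral conditions, which the acid-labile acetals tolerate.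

Step 4
Reactants: 4 1-(bromomethyl)-3,5-bis(methoxymethoxy)benzene
Product: 5 diethyl {[3,5-bis(methoxymethoxy)phenyl]methyl}phosphonate
Conditions: P(OEt)3 (neat), 130 °C, bromoethane distilled off
Reagents that add atoms: triethyl phosphite, CCOP(OCC)OCC
Why: Michaelis–Arbuzov reaction, in which the phosphite displaces the benzylic bromide and bromide then dealkylates the phosphonium salt, is the standard entry to benzylphosphonates and needs no acid or base.

Step 5
Reactants: 6 3,4-dihydroxybenzaldehyde
Product: 7 3,4-bis[(tert-butyldimethylsilyl)oxy]benzaldehyde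
Conditions: TBSCl, imidazole, DMF, rt
Reagents that add atoms: tert-butyldimethylsilyl chloride, CC(C)(C)[Si](C)(C)Cl
Why: Imidazole-promoted silylation of both phenols gives a catechol mask that is orthogonal to the methoxymethyl ethers and is removed by fluoride.

Step 6
Reactants: 5 diethyl {[3,5-bis(methoxymethoxy)phenyl]methyl}phosphonate; 7 3,4-bis[(tert-butyldimethylsilyl)oxy]benzaldehyde
Product: 8 (E)-1,2-bis[(tert-butyldimethylsilyl)oxy]-4-{2-[3,5-bis(methoxymethoxy)phenyl]ethenyl}benzene
Conditions: 5, NaH, 15-crown-5 (cat.), THF, 0 °C; then 7, 0 °C to rt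
Reagents that add atoms: none
Why: Horner–Wadsworth–Emmons olefination of a non-enolisable aryl aldehyde with a benzylphosphonate anion gives the E stilbene, because addition is reversible and the anti-configured oxyanion eliminates diethyl phosphate fastest.

Step 7
Reactants: 8 (E)-1,2-bis[(tert-butyldimethylsilyl)oxy]-4-{2-[3,5-bis(methoxymethoxy)phenyl]ethenyl}benzene
Product: 9 4-[(E)-2-[3,5-bis(methoxymethoxy)phenyl]ethenyl]benzene-1,2-diol
Conditions: TBAF, AcOH, THF, 0 °C, Ar
Reagents that add atoms: none
Why: Fluoride-induced cleavage of the two aryl silyl ethers, buffered with acetic acid so that no air-sensitive catecholate builds up, frees the catechol and leaves the acetals and the olefin untouched.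

Step 8
Reactants: 9 4-[(E)-2-[3,5-bis(methoxymethoxy)phenyl]ethenyl]benzene-1,2-diol (two molecules)
Product: 11 tetra-O-methoxymethyl cassigarol E as the trans racemate (2R*,3R*), via para-quinone methide ether 10 (not isolated)
Conditions: Ag2O (0.6 equiv; 0.5 equiv is the theoretical demand), acetone–toluene 1:2, rt, dark, Ar; filtration through Celite, recovered 9 recycled
Reagents that add atoms: none
Why: Ag2O removes one electron and one proton from the catechol of each molecule of 9; in the molecule that becomes the acceptor the spin of the para-oxygen radical reaches through the ring and the olefin to the carbon bearing the resorcinol ring (C3), where the para oxygen of the second catechol (O4, whose radical is stabilised by its own styryl arm) couples to give quinone methide 10. This is the silver-oxide oxidative coupling of a catechol with a 4-hydroxystyrene-type olefin by which trans-1,4-benzodioxane neolignans are made, run here as a homodimerisation so that donor and acceptor cannot be mismatched. The dioxane ring then closes by 6-exo-trig oxa-Michael addition of the neighbouring hydroxyl O1 to C2 of the quinone methide, which restores the aromatic catechol. C3 is set in the radical coupling without facial bias, so both enantiomers form, and C2 is set relative to C3 because the closure is reversible and settles on the half-chair with both aryl groups pseudo-equatorial, the trans isomer. The step needs O4-to-C3 regiochemistry, secured by the spin distribution described, oxidation at the catechols only, secured by the acetals on both resorcinol rings, and restraint of further oxidation of the catechol that remains in 11, for which the near-theoretical charge of Ag2O and recycling of 9 are intended.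

Step 9
Reactants: 11 tetra-O-methoxymethyl cassigarol E, trans racemate
Product: 12 (2R,3R)-tetra-O-methoxymethyl cassigarol E
Conditions: preparative HPLC, amylose tris(3,5-dimethylphenylcarbamate) on silica, n-hexane–EtOH, rt
Reagents that add atoms: none
Why: Resolution on a chiral stationary phase separates the two enantiomers through diastereomeric adsorption on the helical polysaccharide carbamate without touching any bond at C2 or C3, and the (2R,3R) fraction is to be identified by its ECD spectrum against calculation.

Step 10
Reactants: 12 (2R,3R)-tetra-O-methoxymethyl cassigarol E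
Product: 13 cassigarol E
Conditions: conc. aq. HCl (cat.), MeOH, 45 °C, Ar
Reagents that add atoms: none
Why: Acid-catalysed acetal exchange with methanol removes the four methoxymethyl groups as dimethoxymethane, and the configuration should hold because C3 has no para oxygen and cannot ionise, while a reversible opening at C2 can only return to the trans ring.

**Compound list**

1 | methyl 3,5-dihydroxybenzoate | COC(=O)c1cc(O)cc(O)c1 | starting material
2 | methyl 3,5-bis(methoxymethoxy)benzoate | COCOc1cc(OCOC)cc(C(=O)OC)c1 | intermediate
3 | [3,5-bis(methoxymethoxy)phenyl]methanol | COCOc1cc(CO)cc(OCOC)c1 | intermediate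
4 | 1-(bromomethyl)-3,5-bis(methoxymethoxy)benzene | COCOc1cc(CBr)cc(OCOC)c1 | intermediate
5 | diethyl {[3,5-bis(methoxymethoxy)phenyl]methyl}phosphonate | CCOP(=O)(Cc1cc(OCOC)cc(OCOC)c1)OCC | intermediate
6 | 3,4-dihydroxybenzaldehyde | O=Cc1ccc(O)c(O)c1 | starting material
7 | 3,4-bis[(tert-butyldimethylsilyl)oxy]benzaldehyde | CC(C)(C)[Si](C)(C)Oc1ccc(C=O)cc1O[Si](C)(C)C(C)(C)C | intermediate
8 | (E)-1,2-bis[(tert-butyldimethylsilyl)oxy]-4-{2-[3,5-bis(methoxymethoxy)phenyl]ethenyl}benzene | COCOc1cc(OCOC)cc(/C=C/c2ccc(O[Si](C)(C)C(C)(C)C)c(O[Si](C)(C)C(C)(C)C)c2)c1 | intermediate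
9 | 4-[(E)-2-[3,5-bis(methoxymethoxy)phenyl]ethenyl]benzene-1,2-diol | COCOc1cc(OCOC)cc(/C=C/c2ccc(O)c(O)c2)c1 | intermediate
10 | 4-{2-[3,5-bis(methoxymethoxy)phenyl]-2-{4-[(E)-2-[3,5-bis(methoxymethoxy)phenyl]ethenyl]-2-hydroxyphenoxy}ethylidene}-2-hydroxycyclohexa-2,5-dien-1-one (para-quinone methide ether; racemic at the ether carbon, the S half that leads to 12 is drawn) | COCOc1cc(OCOC)cc(/C=C/c2ccc(O[C@@H](C=C3C=CC(=O)C(O)=C3)c3cc(OCOC)cc(OCOC)c3)c(O)c2)c1 | intermediate (not isolated)
11 | 4-[(2R*,3R*)-3-[3,5-bis(methoxymethoxy)phenyl]-7-{(E)-2-[3,5-bis(methoxymethoxy)phenyl]ethenyl}-2,3-dihydro-1,4-benzodioxin-2-yl]benzene-1,2-diol (tetra-O-methoxymethyl cassigarol E, trans racemate; the 2R,3R half is drawn) | COCOc1cc(OCOC)cc(/C=C/c2ccc3c(c2)O[C@H](c2ccc(O)c(O)c2)[C@@H](c2cc(OCOC)cc(OCOC)c2)O3)c1 | intermediate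
12 | 4-[(2R,3R)-3-[3,5-bis(methoxymethoxy)phenyl]-7-{(E)-2-[3,5-bis(methoxymethoxy)phenyl]ethenyl}-2,3-dihydro-1,4-benzodioxin-2-yl]benzene-1,2-diol (single enantiomer) | COCOc1cc(OCOC)cc(/C=C/c2ccc3c(c2)O[C@H](c2ccc(O)c(O)c2)[C@@H](c2cc(OCOC)cc(OCOC)c2)O3)c1 | intermediate
13 | cassigarol E, 4-[(2R,3R)-3-(3,5-dihydroxyphenyl)-7-[(E)-2-(3,5-dihydroxyphenyl)ethenyl]-2,3-dihydro-1,4-benzodioxin-2-yl]benzene-1,2-diol | Oc1cc(O)cc(/C=C/c2ccc3c(c2)O[C@H](c2ccc(O)c(O)c2)[C@@H](c2cc(O)cc(O)c2)O3)c1 | target

**Count**

Total steps: 10. Longest linear sequence: 9 steps (steps 1, 2, 3, 4, 6, 7, 8, 9, 10 from compound 1); step 5 is the one-step side branch from compound 6.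

**Steps most likely to fail**

Step 8. The catechol that remains in 11 is still a competent donor, so further oxidation and growth of trimers and higher oligomers should increase with conversion. Carbon–carbon coupling at the olefinic carbons or at the ring position ortho to the catechol oxygen may also compete with O4–C3 coupling. The fallback sets out from 9 and 6, uses 5, and returns at 11. It makes the dioxane by hetero-coupling and adds the styryl arm afterwards. Stilbene 9 is oxidised with Ag2CO3 in acetone–toluene in the presence of an excess of 3,4-dihydroxybenzaldehyde 6, which has no olefin and can act only as the donor catechol. This known silver-salt cross-coupling of a catechol aldehyde with a 4-hydroxystyrene should give racemic trans-2-(3,4-dihydroxyphenyl)-3-[3,5-bis(methoxymethoxy)phenyl]-2,3-dihydro-1,4-benzodioxine-7-carbaldehyde F1. The regiochemistry of this cross-coupling is less certain than in the homodimerisation, and the isomer with the formyl group para to O1 would have to be removed at this point. Silylation with TBSCl and imidazole in DMF should give trans-2-{3,4-bis[(tert-butyldimethylsilyl)oxy]phenyl}-3-[3,5-bis(methoxymethoxy)phenyl]-2,3-dihydro-1,4-benzodioxine-7-carbaldehyde F2. Horner–Wadsworth–Emmons olefination with phosphonate 5 (NaH, 15-crown-5, THF) should then give the bis(tert-butyldimethylsilyl) ether of tetra-O-methoxymethyl cassigarol E F3. Desilylation with TBAF and AcOH returns 11.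

Step 6. The base may cleave or shift the aryl silyl ethers before addition, which leaves a phenoxide-deactivated aldehyde that no longer accepts the phosphonate anion and stalls the olefination. The fallback sets out from 6 and 5 and returns at 9, with the catechol carried through as base-stable allyl ethers. Compound 6 is alkylated with allyl bromide and K2CO3 in DMF to 3,4-bis(prop-2-enyloxy)benzaldehyde F4. Olefination with 5 (NaH, THF) should give (E)-1,2-bis(prop-2-enyloxy)-4-{2-[3,5-bis(methoxymethoxy)phenyl]ethenyl}benzene F5. Tsuji–Trost allyl transfer to morpholine with the zerovalent palladium catalyst Pd(PPh3)4 in THF frees the catechol and gives 9.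

Step 10. Methoxymethyl cations may be captured by the liberated, electron-rich resorcinol rings (Friedel–Crafts alkylation). Acid may also open the C2–O1 benzylic ether, with capture by methanol or partial drift to the cis ring, and the hexaphenol may oxidise in air. The fallback sets out from 12 and returns at 13, exchanging the acetals for silyl ethers under non-protic conditions. TESOTf with 2,2'-bipyridyl in CH2Cl2 (0 °C to rt) is known to convert aryl methoxymethyl ethers directly into aryl triethylsilyl ethers. It should also silylate the free catechol, giving cassigarol E hexakis(triethylsilyl) ether F6, which is purified on silica. Desilylation with TBAF and AcOH in THF at 0 °C then gives 13, with no free methoxymethyl cation and no Brønsted acid at any point.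

**Further compounds**

F1 | step 8 | trans-2-(3,4-dihydroxyphenyl)-3-[3,5-bis(methoxymethoxy)phenyl]-2,3-dihydro-1,4-benzodioxine-7-carbaldehyde (racemate; 2R,3R drawn) | O=Cc1ccc2c(c1)O[C@H](c1ccc(O)c(O)c1)[C@@H](c1cc(OCOC)cc(OCOC)c1)O2
F2 | step 8 | trans-2-{3,4-bis[(tert-butyldimethylsilyl)oxy]phenyl}-3-[3,5-bis(methoxymethoxy)phenyl]-2,3-dihydro-1,4-benzodioxine-7-carbaldehyde (racemate; 2R,3R drawn) | O=Cc1ccc2c(c1)O[C@H](c1ccc(O[Si](C)(C)C(C)(C)C)c(O[Si](C)(C)C(C)(C)C)c1)[C@@H](c1cc(OCOC)cc(OCOC)c1)O2
F3 | step 8 | bis(tert-butyldimethylsilyl) ether of tetra-O-methoxymethyl cassigarol E (racemate; 2R,3R drawn) | COCOc1cc(OCOC)cc(/C=C/c2ccc3c(c2)O[C@H](c2ccc(O[Si](C)(C)C(C)(C)C)c(O[Si](C)(C)C(C)(C)C)c2)[C@@H](c2cc(OCOC)cc(OCOC)c2)O3)c1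
F4 | step 6 | 3,4-bis(prop-2-enyloxy)benzaldehyde | C=CCOc1ccc(C=O)cc1OCC=C
F5 | step 6 | (E)-1,2-bis(prop-2-enyloxy)-4-{2-[3,5-bis(methoxymethoxy)phenyl]ethenyl}benzene | COCOc1cc(OCOC)cc(/C=C/c2ccc(OCC=C)c(OCC=C)c2)c1
F6 | step 10 | (2R,3R)-cassigarol E hexakis(triethylsilyl) ether | CC[Si](CC)(CC)Oc1cc(O[Si](CC)(CC)CC)cc(/C=C/c2ccc3c(c2)O[C@H](c2ccc(O[Si](CC)(CC)CC)c(O[Si](CC)(CC)CC)c2)[C@@H](c2cc(O[Si](CC)(CC)CC)cc(O[Si](CC)(CC)CC)c2)O3)c1
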